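**Retrosynthetic overview** (germacrane numbering C1–C15)

1. 17 ⇐ 16: the last step forms C1–C2 at the acetal carbon in a visible-light Ni/HAT step, closing the ten-membered ring and creating the bridged ketal. The 2-alkenyl ketal is only made inside the macrocycle, where ring strain blocks loss of MeOH to a furan.
2. 16 ⇐ 14 (tigloylation) ⇐ 10 + 13: indium Barbier allylation forms C7–C8 and the α-methylene lactone, with C7 and C8 set by C6.
3. 10 ⇐ 7 + 8 by esterification and ring-closing metathesis; 7 ⇐ 5 by converting the butenolide into a methyl acetal.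
4. 5 ⇐ 4 by Cu-catalysed anti-carbomagnesiation and CO2 trapping; 4 ⇐ D-xylose, whose C2 and C3 become C5 and C6; 13 ⇐ but-3-yn-1-ol.
5. Ring order: left five-membered O-ring (butenolide, then dihydrofuran acetal) → right butenolide → α-methylene-γ-lactone → ten-membered carbocycle with the 2,5-epoxy ketal bridge.

Assumption: the SMILES is read as (2S,5S,6S,7R,8S), 1(10)E, with an (E)-2-methylbut-2-enoate (tiglate). Compounds 7, 9, 10, 14 and 16 are carried as epimer mixtures at the acetal carbon (C2); both epimers converge in the last step.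

**Route**

Step 1
Reactants: 1, D-xylose
Product: 2, methyl D-xylofuranoside (α/β)
Conditions: AcCl (cat.), MeOH, rt, 4 h; NaHCO3
Reagents that add atoms: methanol, CO
Why: Kinetic Fischer glycosidation gives the furanosides first and leaves C2 and C3 (future C5 and C6) untouched.

Step 2
Reactants: 2, methyl D-xylofuranoside
Product: 3, methyl 5-deoxy-5-iodo-D-xylofuranoside
Conditions: PPh3, I2, imidazole, THF, 65 °C
Reagents that add atoms: iodine, II
Why: Appel-type (Garegg) iodination is selective for the only primary hydroxyl of the unprotected glycoside.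

Step 3
Reactants: 3, methyl 5-deoxy-5-iodo-D-xylofuranoside
Product: 4, (3S,4S)-hex-1-en-5-yne-3,4-diol
Conditions: Zn dust, THF/H2O 4:1, sonication, 40 °C; filter; then dimethyl (1-diazo-2-oxopropyl)phosphonate, K2CO3, MeOH, 0 °C→rt (one pot, aldehyde not isolated)
Reagents that add atoms: Ohira–Bestmann reagent, CC(=O)C(=[N+]=[N-])P(=O)(OC)OC
Why: Bernet–Vasella reductive fragmentation releases (2R,3S)-2,3-dihydroxypent-4-enal, and Ohira–Bestmann (Seyferth–Gilbert) homologation turns the aldehyde into the terminal alkyne without touching the two carbinol centres.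

Step 4
Reactants: 4, (3S,4S)-hex-1-en-5-yne-3,4-diol
Product: 5, (5S)-5-[(1S)-1-hydroxyprop-2-en-1-yl]-4-methylfuran-2(5H)-one
Conditions: MeMgBr (6 equiv), CuI (20 mol %), THF, −20 °C→rt; CO2 (g), −20 °C→rt; 2 M HCl
Reagents that add atoms: methylmagnesium bromide, C[Mg]Br; carbon dioxide, O=C=O
Why: Alkoxide-directed Cu-catalysed anti-carbomagnesiation (Duboudin type) puts Me on the internal alkyne carbon and Mg on the terminal carbon cis to the carbinol, so carboxylation gives the Z-γ-hydroxy acid, which lactonises to the β-methylbutenolide and leaves the allylic OH free.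

Step 5
Reactants: 5
Product: 6, (5S)-5-[(1S)-1-(tert-butyldimethylsilyloxy)prop-2-en-1-yl]-4-methylfuran-2(5H)-one
Conditions: TBSCl, imidazole, DMF, 0 °C→rt
Reagents that add atoms: TBSCl, C[Si](C)(Cl)C(C)(C)C
Why: Silylation blocks the C6 hydroxyl so the lactol made next can only exist as the five-membered ring.

Step 6
Reactants: 6
Product: 7, (1S)-1-[(2S)-5-methoxy-3-methyl-2,5-dihydrofuran-2-yl]prop-2-en-1-ol (about 1:1 at the acetal carbon)
Conditions: DIBAL-H, CH2Cl2, −78 °C, Rochelle work-up; crude lactol: PPTS (5 mol %), MeOH, 0 °C, 30 min, then Et3N; solvent switch, TBAF, THF, 0 °C (telescoped, no intermediate purification; Et3N-deactivated silica)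
Reagents that add atoms: methanol, CO
Why: Partial lactone reduction and kinetic acetalisation through the cyclic allylic oxocarbenium ion give the methyl acetal (a protected Z-γ-hydroxy-enal), and fluoride desilylation under non-acidic conditions frees the C6 hydroxyl without ring-size isomerisation or aromatisation.

Step 7
Reactants: 7; 8, 2-(bromomethyl)acrylic acid
Product: 9, (1S)-1-[(2S)-5-methoxy-3-methyl-2,5-dihydrofuran-2-yl]prop-2-en-1-yl 2-(bromomethyl)acrylate
Conditions: DCC, DMAP (5 mol %), CH2Cl2, −20→0 °C
Reagents that add atoms: 2-(bromomethyl)acrylic acid (8), OC(=O)C(=C)CBr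
Why: Steglich esterification acylates the only free hydroxyl with retention at C6.

Step 8
Reactants: 9
Product: 10, (5S)-3-(bromomethyl)-5-[(2S)-5-methoxy-3-methyl-2,5-dihydrofuran-2-yl]furan-2(5H)-one
Conditions: Hoveyda–Grubbs II (5 mol %), toluene (0.01 M), 80 °C
Reagents that add atoms: none
Why: Ring-closing metathesis between the vinyl group and the acrylate (loss of ethylene) forms the 3-(bromomethyl)butenolide, while the trisubstituted dihydrofuran olefin is inert and C6 is untouched.

Step 9
Reactants: 11, but-3-yn-1-ol
Product: 12, (E)-4-bromo-3-methylbut-3-en-1-ol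
Conditions: Me3Al (3 equiv), Cp2ZrCl2 (0.25 equiv), CH2Cl2, 0 °C→rt; then NBS, THF, −30 °C
Reagents that add atoms: trimethylaluminium, C[Al](C)C; N-bromosuccinimide, O=C1CCC(=O)N1Br
Why: Negishi Zr-catalysed syn-carboalumination followed by bromodealumination with retention gives the E-trisubstituted alkenyl bromide.

Step 10
Reactants: 12
Product: 13, (E)-4-bromo-3-methylbut-3-enal
Conditions: Dess–Martin periodinane, NaHCO3, CH2Cl2, 0 °C; used at once
Reagents that add atoms: none
Why: Buffered Dess–Martin oxidation gives the β,γ-unsaturated aldehyde without migration of the double bond into conjugation.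

Step 11
Reactants: 10; 13
Product: 14, (4R,5S)-4-[(1S,3E)-4-bromo-1-hydroxy-3-methylbut-3-en-1-yl]-5-[(2S)-5-methoxy-3-methyl-2,5-dihydrofuran-2-yl]-3-methylideneoxolan-2-one
Conditions: In powder, THF/H2O 2:1, 0 °C→rt
Reagents that add atoms: none
Why: Barbier allylation through a closed Zimmerman–Traxler transition state bonds C7 to the aldehyde on the butenolide face anti to the C6 substituent (C6/C7 trans) and, because the ring fixes the γ-substituent E, gives the anti C7/C8 relationship, i.e. (7R,8S), while generating the exo-methylene lactone.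

Step 12
Reactants: 14; 15, tigloyl chloride
Product: 16, the C8 (E)-2-methylbut-2-enoate of 14
Conditions: Et3N, DMAP (cat.), CH2Cl2, 0 °C
Reagents that add atoms: tigloyl chloride (15), C/C=C(\C)C(Cl)=O
Why: Standard acylation of the secondary alcohol with retention at C8; the ester also deactivates the C8–H towards hydrogen-atom abstraction in the next step.

Step 13
Reactants: 16
Product: 17, 2β-methoxy-2-deethoxy-8-O-deacylphantomolin-8-O-tiglinate
Conditions: Ir[dF(CF3)ppy]2(dtbbpy)PF6 (2 mol %), NiBr2·dtbbpy (25 mol %), 3-acetoxyquinuclidine (1.5 equiv), MeCN, 2 mM (syringe-pump addition), 450 nm LEDs, 25 °C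
Reagents that add atoms: none
Why: Proposed new method: the photogenerated quinuclidinium radical cation abstracts the most hydridic C–H (the allylic O,O-acetal C2–H), both acetal epimers giving one planar 2-methoxy-2,5-dihydrofuran-2-yl radical; Ni capture, intramolecular oxidative addition of the alkenyl bromide and reductive elimination then forge C1–C2 and the ten-membered ring, where only the cis-2,5-bridged ketal is geometrically possible so C5 fixes C2 (OMe exo, 2β) and the alkenyl geometry is retained (1(10)E); the closest known reaction type is Ni/photoredox HAT C(sp3)–H arylation of ethers and of the 1,3-dioxolane acetal C–H with aryl halides, and an intramolecular alkenylation at a substituted acetal C–H to make a ketal and a macrocycle has not been shown.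

**Compound list**

1 | D-xylose | O=C[C@H](O)[C@@H](O)[C@H](O)CO | starting material
2 | methyl D-xylofuranoside (α/β) | COC1O[C@H](CO)[C@H](O)[C@H]1O | intermediate
3 | methyl 5-deoxy-5-iodo-D-xylofuranoside (α/β) | COC1O[C@H](CI)[C@H](O)[C@H]1O | intermediate
4 | (3S,4S)-hex-1-en-5-yne-3,4-diol | C=C[C@H](O)[C@@H](O)C#C | intermediate
5 | (5S)-5-[(1S)-1-hydroxyprop-2-en-1-yl]-4-methylfuran-2(5H)-one | CC1=CC(=O)O[C@@H]1[C@@H](O)C=C | intermediate
6 | (5S)-5-[(1S)-1-(tert-butyldimethylsilyloxy)prop-2-en-1-yl]-4-methylfuran-2(5H)-one | CC1=CC(=O)O[C@@H]1[C@@H](O[Si](C)(C)C(C)(C)C)C=C | intermediate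
7 | (1S)-1-[(2S)-5-methoxy-3-methyl-2,5-dihydrofuran-2-yl]prop-2-en-1-ol (acetal epimers) | COC1C=C(C)[C@H](O1)[C@@H](O)C=C | intermediate
8 | 2-(bromomethyl)acrylic acid | OC(=O)C(=C)CBr | starting material
9 | (1S)-1-[(2S)-5-methoxy-3-methyl-2,5-dihydrofuran-2-yl]prop-2-en-1-yl 2-(bromomethyl)acrylate | COC1C=C(C)[C@H](O1)[C@@H](OC(=O)C(=C)CBr)C=C | intermediate
10 | (5S)-3-(bromomethyl)-5-[(2S)-5-methoxy-3-methyl-2,5-dihydrofuran-2-yl]furan-2(5H)-one | COC1C=C(C)[C@H](O1)[C@H]1OC(=O)C(CBr)=C1 | intermediate
11 | but-3-yn-1-ol | OCCC#C | starting material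
12 | (E)-4-bromo-3-methylbut-3-en-1-ol | OCC/C(C)=C/Br | intermediate
13 | (E)-4-bromo-3-methylbut-3-enal | O=CC/C(C)=C/Br | intermediate
14 | (4R,5S)-4-[(1S,3E)-4-bromo-1-hydroxy-3-methylbut-3-en-1-yl]-5-[(2S)-5-methoxy-3-methyl-2,5-dihydrofuran-2-yl]-3-methylideneoxolan-2-one | C=C1C(=O)O[C@@H]([C@H]1[C@@H](O)C/C(C)=C/Br)[C@H]1OC(OC)C=C1C | intermediate
15 | tigloyl chloride, (E)-2-methylbut-2-enoyl chloride | C/C=C(\C)C(Cl)=O | starting material
16 | (1S,3E)-4-bromo-1-{(2S,3R)-2-[(2S)-5-methoxy-3-methyl-2,5-dihydrofuran-2-yl]-4-methylidene-5-oxooxolan-3-yl}-3-methylbut-3-en-1-yl (2E)-2-methylbut-2-enoate | C=C1C(=O)O[C@@H]([C@H]1[C@@H](OC(=O)/C(C)=C/C)C/C(C)=C/Br)[C@H]1OC(OC)C=C1C | intermediate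
17 | 2β-methoxy-2-deethoxy-8-O-deacylphantomolin-8-O-tiglinate, (2S,5S,6S,7R,8S) | C=C1C(=O)O[C@H]2[C@H]1[C@@H](OC(=O)/C(C)=C/C)C/C(C)=C/[C@@]1(OC)C=C(C)[C@@H]2O1 | target

**Step count**

Total steps: 13. Longest linear sequence: 11 (steps 1–8, then 11–13).

**Steps most likely to fail, with fallbacks**

1. Step 13 (the proposed new step). Risks are addition of the C2/C4-delocalised radical to the α-methylene lactone, oligomerisation, and oxidation of the radical to a furanium ion. Fallback with known chemistry:
   - make the iodide analogue of 16 (I2 quench in step 9);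
   - hydrolyse the methyl acetal to the lactol (PPTS, acetone/H2O);
   - close the ring by a conventional CrCl2/NiCl2 Nozaki–Hiyama–Kishi addition of the alkenyl iodide to the ring-opened Z-γ-hydroxy-enal at high dilution;
   - oxidise the bis-allylic C2 alcohol with MnO2, which gives the transannular hemiketal, and ketalise with CSA/MeOH.

2. Step 4 (directed methyl-carbomagnesiation and carboxylation on the unprotected diol). Risks are sluggish methyl transfer and competing deprotonation of the alkyne. Fallback: bis-silylate 4, lithiate the alkyne and trap with ClCO2Me to the ynoate, syn-add Me2CuLi at −78 °C to the Z-β-methyl enoate, then TBAF, which desilylates and lactonises to 5. This replaces directed carbometalation with conjugate addition.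

3. Step 3 (one-pot Zn fragmentation and alkyne homologation through an unprotected, water-soluble α,β-dihydroxy aldehyde). Risks are base-induced isomerisation and poor recovery. Fallback: take C5/C6 from L-tartaric acid instead. From 2,3-O-isopropylidene-L-threitol: mono-TBS, Swern/Wittig methylenation, TBAF, Swern/Ohira–Bestmann, then aqueous acid to 4, all on protected, extractable intermediates.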